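**Retrosynthetic overview**
1. The last disconnection removes three MOM ethers (O3, O7, O4') from the finished four-ring skeleton: flavonol rings A, C and B, with pyran ring D fused at C2'–C3'.
2. Key disconnection: ring D is opened at O3'–C(CH3)2 to an o-quinone methide, traced back through a 2'-allenylphenol to a 3'-O-(1,1-dimethylpropargyl) ether. In the same operation the C8 prenyl group is traced back to a 5-O-prenyl ether. The precursor is therefore an isomer with both C5 units still on oxygen and with C8 and C2' unsubstituted.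
3. Enabling feature: O3' of ring B lies between C4' (oxygen-bearing) and C2', its only ortho C–H and the future C4a of ring D. C8 of ring A is para to O5, whose only open ortho carbon is C6. Each oxygen can thus pass its C5 unit to one carbon only, and the crowded C2' beside the C2–C1' axis is filled intramolecularly.
4. Ring C comes from Baker–Venkataraman acyl transfer and cyclodehydration of an aryl ester. The ester joins a phloroacetophenone that carries O3 as an α-OMOM group to a benzoic acid with only one ortho substituent.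
5. The 1,1-dimethylallyl group at C6' comes from a γ-selective Suzuki–Miyaura coupling on a 2-bromobenzoate. Rings A and B are bought, ring C is formed next, ring D last.

Key step: step 13

Remark: the C2–C1' axis carries two ortho substituents on ring B and may be a stereogenic axis. The target SMILES defines no configuration, so the material is taken as racemic with respect to it.

**Step 1**
Reactants: 1 methyl 2-bromo-4,5-dimethoxybenzoate
Product: 2 methyl 2-bromo-4,5-dihydroxybenzoate
Conditions: BBr3 (2.5 equiv), CH2Cl2, −78 °C to 0 °C; then H2O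
Reagents that add atoms: none
Why: Lewis-acid aryl methyl ether cleavage with BBr3 should free both phenols through a cyclic catechol borate, while the aryl bromide and, at or below 0 °C, the methyl ester are left alone.

**Step 2**
Reactants: 2 methyl 2-bromo-4,5-dihydroxybenzoate
Product: 3 methyl 2-bromo-5-hydroxy-4-(methoxymethoxy)benzoate
Conditions: MOMCl (1.05 equiv), K2CO3 (1.05 equiv), acetone, 0 °C to rt
Reagents that add atoms: chloromethyl methyl ether, COCCl
Why: Williamson-type O-alkylation under acidity control: the 4-OH is para to the ester and more acidic than the 5-OH, so one equivalent of weak base should give the 4-O-MOM ether, as is usual for protocatechuic esters.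

**Step 3**
Reactants: 3 methyl 2-bromo-5-hydroxy-4-(methoxymethoxy)benzoate
Product: 4 methyl 5-hydroxy-4-(methoxymethoxy)-2-(2-methylbut-3-en-2-yl)benzoate
Conditions: 3-methylbut-2-enylboronic acid pinacol ester (1.5 equiv), Pd(OAc)2 (3 mol %), 1,1'-bis(di-tert-butylphosphino)ferrocene (4 mol %), K3PO4 (3 equiv), degassed THF/H2O, 60 °C
Reagents that add atoms: 3-methylbut-2-enylboronic acid pinacol ester, CC(C)=CCB1OC(C)(C)C(C)(C)O1
Why: γ-Selective Suzuki–Miyaura allyl–aryl coupling: SE2' transmetalation places palladium on the tertiary allyl carbon and the bulky wide-bite-angle diphosphine should force reductive elimination before σ–π–σ isomerisation, which builds the quaternary benzylic carbon of the 1,1-dimethylallyl group (no stereocentre).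

**Step 4**
Reactants: 4 methyl 5-hydroxy-4-(methoxymethoxy)-2-(2-methylbut-3-en-2-yl)benzoate
Product: 5 methyl 4-(methoxymethoxy)-2-(2-methylbut-3-en-2-yl)-5-(2-methylbut-3-yn-2-yloxy)benzoate
Conditions: 3-chloro-3-methylbut-1-yne (1.5 equiv), DBU (1.6 equiv), CuCl2·2H2O (1 mol %), MeCN, 0 °C to rt
Reagents that add atoms: 3-chloro-3-methylbut-1-yne, CC(C)(Cl)C#C
Why: Copper-catalysed O-propargylation of a phenol with a tertiary propargylic chloride, a standard entry to aryl 1,1-dimethylpropargyl ethers, should alkylate the only free OH at 0 °C without touching ester, MOM ether or vinyl group.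

**Step 5**
Reactants: 5 methyl 4-(methoxymethoxy)-2-(2-methylbut-3-en-2-yl)-5-(2-methylbut-3-yn-2-yloxy)benzoate
Product: 6 4-(methoxymethoxy)-2-(2-methylbut-3-en-2-yl)-5-(2-methylbut-3-yn-2-yloxy)benzoic acid
Conditions: KOH (5 equiv), MeOH/H2O, 65 °C; then 1 M HCl, 0 °C, to pH 4
Reagents that add atoms: potassium hydroxide, [K+].[OH-]
Why: Saponification (BAc2 ester hydrolysis) needs heat because of the ortho tert-alkyl group but meets only base-stable groups, and cold acidification to pH 4 spares the MOM ether.

**Step 6**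
Reactants: 7 1-(2,4,6-trihydroxyphenyl)ethanone
Product: 8 1-[2,6-dihydroxy-4-(methoxymethoxy)phenyl]ethanone
Conditions: MOMCl (1.0 equiv), K2CO3 (1.0 equiv), acetone, 0 °C to rt
Reagents that add atoms: chloromethyl methyl ether, COCCl
Why: Williamson-type O-alkylation under acidity control: the 4-OH is the only phenol of 7 that is not hydrogen-bonded to the ketone, so it should react first with one equivalent of MOMCl.

**Step 7**
Reactants: 8 1-[2,6-dihydroxy-4-(methoxymethoxy)phenyl]ethanone
Product: 9 1-[2-hydroxy-4-(methoxymethoxy)-6-(3-methylbut-2-enyloxy)phenyl]ethanone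
Conditions: 1-bromo-3-methylbut-2-ene (1.05 equiv), K2CO3 (1.1 equiv), acetone, reflux
Reagents that add atoms: 1-bromo-3-methylbut-2-ene, CC(C)=CCBr
Why: Williamson ether synthesis: the two remaining OH groups are equivalent, and after the first O-prenylation the last one is held in a strong hydrogen bond to the ketone, which should stop the reaction at the monoether.

**Step 8**
Reactants: 9 1-[2-hydroxy-4-(methoxymethoxy)-6-(3-methylbut-2-enyloxy)phenyl]ethanone
Product: 10 2-hydroxy-1-[2-hydroxy-4-(methoxymethoxy)-6-(3-methylbut-2-enyloxy)phenyl]ethanone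
Conditions: KN(SiMe3)2 (2.2 equiv), THF, −78 °C; 2-(benzenesulfonyl)-3-phenyloxaziridine (1.2 equiv), −78 °C; AcOH
Reagents that add atoms: 2-(benzenesulfonyl)-3-phenyloxaziridine, O=S(=O)(c1ccccc1)N1OC1c1ccccc1
Why: Davis oxidation: the phenoxide–enolate dianion should take up oxygen from the N-sulfonyloxaziridine at the enolate carbon, and this oxidant does not epoxidise the prenyl double bond at −78 °C.

**Step 9**
Reactants: 10 2-hydroxy-1-[2-hydroxy-4-(methoxymethoxy)-6-(3-methylbut-2-enyloxy)phenyl]ethanone
Product: 11 1-[2-hydroxy-4-(methoxymethoxy)-6-(3-methylbut-2-enyloxy)phenyl]-2-(methoxymethoxy)ethanone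
Conditions: MOMCl (1.2 equiv), i-Pr2NEt (1.5 equiv), CH2Cl2, 0 °C to rt
Reagents that add atoms: chloromethyl methyl ether, COCCl
Why: MOM ether formation with an amine base should take the primary alcohol only, since the last chelated phenol of such acetophenones does not react under these conditions.

**Step 10**
Reactants: 6 4-(methoxymethoxy)-2-(2-methylbut-3-en-2-yl)-5-(2-methylbut-3-yn-2-yloxy)benzoic acid; 11 1-[2-hydroxy-4-(methoxymethoxy)-6-(3-methylbut-2-enyloxy)phenyl]-2-(methoxymethoxy)ethanone
Product: 13 2-[2-(methoxymethoxy)acetyl]-5-(methoxymethoxy)-3-(3-methylbut-2-enyloxy)phenyl 4-(methoxymethoxy)-2-(2-methylbut-3-en-2-yl)-5-(2-methylbut-3-yn-2-yloxy)benzoate, via acid chloride 12 (not isolated)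
Conditions: 6, 1-chloro-N,N,2-trimethylprop-1-en-1-amine (1.1 equiv), CH2Cl2, 0 °C; then 11, Et3N (2 equiv), DMAP (20 mol %), 0 °C to rt
Reagents that add atoms: none
Why: Neutral acid chloride formation with an α-chloroenamine followed by DMAP-catalysed O-acylation avoids free HCl (MOM ethers) and should overcome the hindrance of both partners.

**Step 11**
Reactants: 13 aryl ester from step 10
Product: 14 1-[2-hydroxy-4-(methoxymethoxy)-6-(3-methylbut-2-enyloxy)phenyl]-2-(methoxymethoxy)-3-[4-(methoxymethoxy)-2-(2-methylbut-3-en-2-yl)-5-(2-methylbut-3-yn-2-yloxy)phenyl]propane-1,3-dione (racemic)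
Conditions: KOt-Bu (2.5 equiv), THF, 0 °C to rt; AcOH
Reagents that add atoms: none
Why: Baker–Venkataraman rearrangement: the α-alkoxy enolate attacks the neighbouring aryl ester through a six-membered transition state, so that the C3–C2 bond forms intramolecularly at a carbonyl with only one ortho substituent; the new stereocentre is racemic, enolisable and erased in step 12.

**Step 12**
Reactants: 14 α-(methoxymethoxy)-1,3-diketone from step 11
Product: 15 3,7-bis(methoxymethoxy)-2-[4-(methoxymethoxy)-2-(2-methylbut-3-en-2-yl)-5-(2-methylbut-3-yn-2-yloxy)phenyl]-5-(3-methylbut-2-enyloxy)-4H-chromen-4-one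
Conditions: pyridinium p-toluenesulfonate (20 mol %), 4 Å molecular sieves, toluene, 80 °C
Reagents that add atoms: none
Why: Acid-catalysed cyclodehydration of an o-hydroxyaryl 1,3-diketone (6-exo-trig hemiketal formation, then loss of water) closes ring C, and the weak acid in an aprotic solvent should spare MOM, prenyl and propargyl ethers.

**Step 13**
Reactants: 15 bis-ether flavonol from step 12
Product: 20 5-hydroxy-3,7-bis(methoxymethoxy)-2-[8-(methoxymethoxy)-2,2-dimethyl-6-(2-methylbut-3-en-2-yl)-2H-chromen-5-yl]-8-(3-methylbut-2-enyl)-4H-chromen-4-one, via ortho-dienone 16 (not isolated), via 8-prenyl phenol 17 (not isolated), via allenylphenol 18 (not isolated), via o-quinone methide 19 (not isolated)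
Conditions: Eu(fod)3 [tris(6,6,7,7,8,8,8-heptafluoro-2,2-dimethyloctane-3,5-dionato)europium] (10 mol %), NaHCO3, PhCl, argon, sealed vessel, 85 °C, then 150 °C in the same vessel
Reagents that add atoms: none
Why: Two oxygen-to-carbon relays run in one flask: at 85 °C the Eu(fod)3-bound chromone undergoes an aromatic Claisen shift of the 5-O-prenyl group to C6 (dienone 16) and a Cope shift on to C8, and enolisation gives phenol 17 (para-Claisen–Cope rearrangement, known for 5-O-prenyl flavonols). At 150 °C the aryl 1,1-dimethylpropargyl ether of ring B breaks its O–C(CH3)2 bond in a propargyl Claisen shift that makes the C2'–CH bond, enolisation gives allenylphenol 18, and a 1,5-hydrogen shift from O3'–H to the central allene carbon gives the Z-configured o-quinone methide 19. Ring D is then closed by a thermal disrotatory oxa-6π electrocyclisation of 19, in which the carbonyl oxygen O3' bonds to the C(CH3)2 terminus and ring B regains aromaticity, the closest known reaction type being the thermal chromene synthesis from aryl 1,1-dimethylpropargyl ethers. No stereocentre is formed, because the new sp3 carbon carries two methyl groups. Site selectivity is secured by the substrate: of the two carbons ortho to O3' only C2' bears hydrogen (C4' bears OMOM, and a shift to it is reversible and unproductive), and of the two carbons ortho to O5 only C6 is open (C4a is the ring fusion), from where only C8, para to O5, can be reached. In one operation the step makes two C–C bonds and one C–O bond, closes ring D, frees the 5-OH and fills the crowded C2' position beside the C2–C1' axis by intramolecular delivery after ring C is in place.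

**Step 14**
Reactants: 20 tris-MOM ether from step 13
Product: 21 3,5,7-trihydroxy-2-[8-hydroxy-2,2-dimethyl-6-(2-methylbut-3-en-2-yl)-2H-chromen-5-yl]-8-(3-methylbut-2-enyl)-4H-chromen-4-one (CNP0241222.0)
Conditions: HCl (1 M in MeOH), THF, 40 °C
Reagents that add atoms: none
Why: Acid-catalysed acetal exchange (MOM cleavage) in methanol frees O3, O7 and O4' under conditions that are routine for prenylated flavonoids and mild enough to avoid chroman formation between O7 and the C8 prenyl group.

**Compound list**
1 | methyl 2-bromo-4,5-dimethoxybenzoate | COC(=O)c1cc(OC)c(OC)cc1Br | starting material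
2 | methyl 2-bromo-4,5-dihydroxybenzoate | COC(=O)c1cc(O)c(O)cc1Br | intermediate
3 | methyl 2-bromo-5-hydroxy-4-(methoxymethoxy)benzoate | COC(=O)c1cc(O)c(OCOC)cc1Br | intermediate
4 | methyl 5-hydroxy-4-(methoxymethoxy)-2-(2-methylbut-3-en-2-yl)benzoate | COC(=O)c1cc(O)c(OCOC)cc1C(C)(C)C=C | intermediate
5 | methyl 4-(methoxymethoxy)-2-(2-methylbut-3-en-2-yl)-5-(2-methylbut-3-yn-2-yloxy)benzoate | COC(=O)c1cc(OC(C)(C)C#C)c(OCOC)cc1C(C)(C)C=C | intermediate
6 | 4-(methoxymethoxy)-2-(2-methylbut-3-en-2-yl)-5-(2-methylbut-3-yn-2-yloxy)benzoic acid | OC(=O)c1cc(OC(C)(C)C#C)c(OCOC)cc1C(C)(C)C=C | intermediate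
7 | 1-(2,4,6-trihydroxyphenyl)ethanone | CC(=O)c1c(O)cc(O)cc1O | starting material
8 | 1-[2,6-dihydroxy-4-(methoxymethoxy)phenyl]ethanone | CC(=O)c1c(O)cc(OCOC)cc1O | intermediate
9 | 1-[2-hydroxy-4-(methoxymethoxy)-6-(3-methylbut-2-enyloxy)phenyl]ethanone | CC(=O)c1c(O)cc(OCOC)cc1OCC=C(C)C | intermediate
10 | 2-hydroxy-1-[2-hydroxy-4-(methoxymethoxy)-6-(3-methylbut-2-enyloxy)phenyl]ethanone | OCC(=O)c1c(O)cc(OCOC)cc1OCC=C(C)C | intermediate
11 | 1-[2-hydroxy-4-(methoxymethoxy)-6-(3-methylbut-2-enyloxy)phenyl]-2-(methoxymethoxy)ethanone | COCOCC(=O)c1c(O)cc(OCOC)cc1OCC=C(C)C | intermediate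
12 | 4-(methoxymethoxy)-2-(2-methylbut-3-en-2-yl)-5-(2-methylbut-3-yn-2-yloxy)benzoyl chloride | ClC(=O)c1cc(OC(C)(C)C#C)c(OCOC)cc1C(C)(C)C=C | intermediate
13 | 2-[2-(methoxymethoxy)acetyl]-5-(methoxymethoxy)-3-(3-methylbut-2-enyloxy)phenyl 4-(methoxymethoxy)-2-(2-methylbut-3-en-2-yl)-5-(2-methylbut-3-yn-2-yloxy)benzoate | COCOCC(=O)c1c(OC(=O)c2cc(OC(C)(C)C#C)c(OCOC)cc2C(C)(C)C=C)cc(OCOC)cc1OCC=C(C)C | intermediate
14 | α-(methoxymethoxy)-1,3-diketone linking rings A and B (racemic, enolisable) | COCOC(C(=O)c1c(O)cc(OCOC)cc1OCC=C(C)C)C(=O)c1cc(OC(C)(C)C#C)c(OCOC)cc1C(C)(C)C=C | intermediate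
15 | 3,7-bis(methoxymethoxy)-2-[4-(methoxymethoxy)-2-(2-methylbut-3-en-2-yl)-5-(2-methylbut-3-yn-2-yloxy)phenyl]-5-(3-methylbut-2-enyloxy)-4H-chromen-4-one | C=CC(C)(C)c1cc(OCOC)c(OC(C)(C)C#C)cc1-c1oc2cc(OCOC)cc(OCC=C(C)C)c2c(=O)c1OCOC | intermediate
16 | ring A ortho-dienone: C5 ketone, C6 sp3 carbon bearing H and 2-methylbut-3-en-2-yl (racemic at C6), ring B as in 15 | C=CC(C)(C)C1C(=O)C2=C(C=C1OCOC)OC(c1cc(OC(C)(C)C#C)c(OCOC)cc1C(C)(C)C=C)=C(OCOC)C2=O | intermediate
17 | 5-hydroxy-8-(3-methylbut-2-enyl) flavonol ether that still carries the 3'-O-(1,1-dimethylpropargyl) group | C=CC(C)(C)c1cc(OCOC)c(OC(C)(C)C#C)cc1-c1oc2c(CC=C(C)C)c(OCOC)cc(O)c2c(=O)c1OCOC | intermediate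
18 | 3'-hydroxy-2'-(3-methylbuta-1,2-dienyl) flavonol ether | C=CC(C)(C)c1cc(OCOC)c(O)c(C=C=C(C)C)c1-c1oc2c(CC=C(C)C)c(OCOC)cc(O)c2c(=O)c1OCOC | intermediate
19 | ring B o-quinone methide: C3' ketone, (Z)-3-methylbut-2-enylidene group at C2' | C=CC(C)(C)C1=C(c2oc3c(CC=C(C)C)c(OCOC)cc(O)c3c(=O)c2OCOC)/C(=C/C=C(C)C)C(=O)C(OCOC)=C1 | intermediate
20 | 5-hydroxy-3,7-bis(methoxymethoxy)-2-[8-(methoxymethoxy)-2,2-dimethyl-6-(2-methylbut-3-en-2-yl)-2H-chromen-5-yl]-8-(3-methylbut-2-enyl)-4H-chromen-4-one | C=CC(C)(C)c1cc(OCOC)c2c(c1-c1oc3c(CC=C(C)C)c(OCOC)cc(O)c3c(=O)c1OCOC)C=CC(C)(C)O2 | intermediate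
21 | 3,5,7-trihydroxy-2-[8-hydroxy-2,2-dimethyl-6-(2-methylbut-3-en-2-yl)-2H-chromen-5-yl]-8-(3-methylbut-2-enyl)-4H-chromen-4-one (CNP0241222.0) | C=CC(C)(C)c1cc(O)c2c(c1-c1oc3c(CC=C(C)C)c(O)cc(O)c3c(=O)c1O)C=CC(C)(C)O2 | target

**Step count**
Total step count: 14.
Longest linear sequence: 10 steps (steps 1–5, then 10–14).

**Steps most likely to fail**

First, step 13.
- Risk: enolisation of the ring A dienone may outrun the Cope shift. The prenyl ether may be lost by retro-ene cleavage. The propargyl shift to the crowded C2' may need temperatures at which the material degrades.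
- Fallback (sets out from 15, comes back at 20): the propargyl relay is replaced by an allyl relay plus an oxidative closure.
- Semihydrogenation of the alkyne (H2, Pd/CaCO3 poisoned with Pb(OAc)2, quinoline, EtOAc) should give the 3'-O-(1,1-dimethylallyl) ether F1.
- Tertiary allyl aryl ethers rearrange well below the temperature a propargyl ether needs. Eu(fod)3 and NaHCO3 in PhCl at about 100 °C should therefore move both C5 units and give the 8,2'-diprenyl-5,3'-diphenol F2.
- DDQ in toluene should then take hydride from the benzylic CH2 of the 2'-prenyl group. This is the only prenyl group with a free ortho phenol. Loss of the proton gives o-quinone methide 19, which closes through the same O3'–C(CH3)2 bond to 20.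

Second, step 3.
- Risk: σ–π–σ isomerisation of the allylpalladium species may be faster than reductive elimination next to the ortho ester, which would transfer the prenyl group through its primary carbon. The boronate may also be lost by protodeboronation.
- Fallback (sets out from 3, comes back at 4): the quaternary carbon is built by enolate arylation instead of allyl transfer.
- Palladium-catalysed α-arylation of 2-methylpropanal (Pd(OAc)2, rac-BINAP, Cs2CO3, dioxane, 80 °C) should give the neopentyl aldehyde F3.
- Wittig methylenation (CH3PPh3Br, KOt-Bu in excess to cover the phenol, THF, 0 °C) then gives 4.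

Third, step 11.
- Risk: attack of the enolate on the ester carbonyl beside the tert-alkyl group may be too slow, so that ester cleavage and acyl scrambling take over.
- Fallback (sets out from 5 and 11, comes back at 14): the acyl substitution is replaced by addition to a far less hindered aldehyde.
- Reduction of 5 with i-Bu2AlH (CH2Cl2, −78 °C) gives the benzylic alcohol F4, and MnO2 in CH2Cl2 gives the benzaldehyde F5.
- The dianion of 11 (LiN(i-Pr)2, 2.1 equiv, THF, −78 °C) adds to F5 to give the aldol F6 as a mixture of diastereomers. Both stereocentres are erased later.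
- Dess–Martin oxidation (NaHCO3, CH2Cl2) then gives 14.

**Further compounds**
F1 | step 13 | 3,7-bis(methoxymethoxy)-2-[4-(methoxymethoxy)-2-(2-methylbut-3-en-2-yl)-5-(2-methylbut-3-en-2-yloxy)phenyl]-5-(3-methylbut-2-enyloxy)-4H-chromen-4-one | C=CC(C)(C)c1cc(OCOC)c(OC(C)(C)C=C)cc1-c1oc2cc(OCOC)cc(OCC=C(C)C)c2c(=O)c1OCOC
F2 | step 13 | 5-hydroxy-2-[3-hydroxy-4-(methoxymethoxy)-6-(2-methylbut-3-en-2-yl)-2-(3-methylbut-2-enyl)phenyl]-3,7-bis(methoxymethoxy)-8-(3-methylbut-2-enyl)-4H-chromen-4-one | C=CC(C)(C)c1cc(OCOC)c(O)c(CC=C(C)C)c1-c1oc2c(CC=C(C)C)c(OCOC)cc(O)c2c(=O)c1OCOC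
F3 | step 3 | methyl 5-hydroxy-4-(methoxymethoxy)-2-(2-methyl-1-oxopropan-2-yl)benzoate | COC(=O)c1cc(O)c(OCOC)cc1C(C)(C)C=O
F4 | step 11 | [4-(methoxymethoxy)-2-(2-methylbut-3-en-2-yl)-5-(2-methylbut-3-yn-2-yloxy)phenyl]methanol | OCc1cc(OC(C)(C)C#C)c(OCOC)cc1C(C)(C)C=C
F5 | step 11 | 4-(methoxymethoxy)-2-(2-methylbut-3-en-2-yl)-5-(2-methylbut-3-yn-2-yloxy)benzaldehyde | O=Cc1cc(OC(C)(C)C#C)c(OCOC)cc1C(C)(C)C=C
F6 | step 11 | 3-hydroxy-1-[2-hydroxy-4-(methoxymethoxy)-6-(3-methylbut-2-enyloxy)phenyl]-2-(methoxymethoxy)-3-[4-(methoxymethoxy)-2-(2-methylbut-3-en-2-yl)-5-(2-methylbut-3-yn-2-yloxy)phenyl]propan-1-one (mixture of diastereomers) | COCOC(C(=O)c1c(O)cc(OCOC)cc1OCC=C(C)C)C(O)c1cc(OC(C)(C)C#C)c(OCOC)cc1C(C)(C)C=C
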